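## The problem

Compound 20 is a labdane: a trans-fused decalin (rings A and B) with five stereocentres (C5, C6, C8, C9, C10) and a C9 side chain of two methylenes that ends in an α-substituted butenolide (C13=C14, lactone from C16 to O–C15). The hardest centre is C9, a fully substituted carbinol between the quaternary C10 and the methyl-bearing C8. Its hydroxyl is axial on the α face, anti to the axial C10 methyl, and the neighbouring C8 hydrogen is axial on the β face. C5 and C10 cannot epimerise and can therefore steer the rest: the axial C10 methyl (C20) screens the β face of ring B, and the trans fusion fixes which positions at C6, C8 and C9 are axial. The equatorial C6 acetate is cleaved by nucleophilic base and is enolisable. The free tertiary C9 alcohol ionises in acid, and the butenolide tolerates neither hydride, strong base nor hydrogenation, so it must appear last. The opening is that H on C8 and O on C9 are trans-diaxial neighbours, the formal anti adduct of H–O across a C8=C9 alkene, and that the butenolide carbonyl carbon C16 lies four bonds from C9 (C9–C11–C12–C13–C16). A C16 carboxyl on that tether can therefore deliver the C9 oxygen intramolecularly as a spiro six-membered lactone. A decalin that already holds C5, C10 and the C6 oxygen in the right configuration is available as (+)-larixol 1.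

## Retrosynthesis

**20 to 18.** The C13=C14 double bond is traced to the β-hydroxy-γ-lactone 18 by elimination across C13–H and C14–O (through mesylate 19). Carrying the butenolide earlier would expose it to the enolate and acid steps. The forward step must activate the secondary C14 hydroxyl in the presence of the tertiary C9 hydroxyl and eliminate into conjugation.

**18 to 16.** The acyl–oxygen bond C16–O15 is cut and the acyl group returned to the C9 oxygen, so that 18 becomes the isomeric δ-lactone diol 17 and, with the C15 oxygen silylated, 16. This keeps the acid-sensitive tertiary alcohol masked as an ester until the last two steps. The forward reaction is an acyl transfer from a congested tertiary oxygen to a primary one, five-membered and downhill.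

**16 to 13 and 14.** The C13–C14 bond is cut as an aldol between the enolate 15 of lactone 13 and aldehyde 14. The neighbouring cut, C12–C13, would join a ready-made butenolide to the chain but needs a C12 electrophile and a butenolide α-anion equivalent. The aldol instead uses the acidity the lactone already has and a commercial two-carbon piece. It requires enolisation of the lactone beside the C6 acetate. The configurations at C13 and C14 do not matter.

**13 to 12 (key step).** The C9–O bond and the C8–H bond are cut, leading to the tetrasubstituted alkene acid 12.
- Intermolecular hydration would not distinguish C8 from C9.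
- Halo- or selenolactonisation would put the electrophile on the open α face and force the oxygen onto the β face of C9; the correct isomer would need a heavy atom axial under C20.
- Epoxidation leaves an oxygen on C8 that must then be removed.
- A proton is the only electrophile small enough to sit axially on the β face of C8, and its addition is reversible, so C8 and C9 can settle to the most stable arrangement.

Compound 12 has three stereocentres instead of five and no lactone ring. The forward step needs C9 rather than C8 capture (tether length), trans-diaxial H and O (equilibration), and capture faster than skeletal rearrangement.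

**12 to 11 to 10.** The acid is traced to its methyl ester 11 (O–CH3 cut) and the C8=C9 alkene to the exocyclic C8=C17 isomer 10. The double-bond migration needs acid, and a free carboxyl would already lactonise during it. The ester holds the carboxyl back so that the key step starts from a defined alkene acid. The ester must then be cleaved without touching the acetate, which calls for attack at the methyl carbon and not at the acyl carbon.

**10 to 8 to 6.** The bond between C13 and the carboxyl carbon is cut in the sense of a one-carbon homologation (Arndt–Eistert, through acid chloride 7, diazoketone 8 and ketene 9). Displacement chemistry from a C12 halide with a two-carbon nucleophile would be longer and would need the chain shortened further first.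

**6 to 4 to 2 to 1.** The acetate is removed (5 is the transient mixed anhydride), and the acid 4 is traced to methyl ketone 2 (haloform, through 3) and then to the vinyl carbinol side chain of 1 (oxidative cleavage). Three side-chain carbons of 1 are discarded and three are put back (one in the homologation, two from 14). That is the price of having C16 as a carboxyl on a three-methylene tether. In return 1 supplies both rings, C5, C10, the C6 oxygen and C8 as an alkene carbon.

## Roads not taken

**Alternative 1:** Both rings are cut at C4–C5 and C9–C10, back to the acyclic trienyl vinylsilane A1. In the forward sense a chiral Brønsted acid protonates C3, the cascade closes rings A and B, and loss of silicon fixes the alkene at C8=C9 in the bicyclic pivalate A2.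
- Merits: the decalin and two stereocentres (C5, C10) come from achiral material, either enantiomer is accessible, and the alkene is placed exactly where the hydro-oxygenation needs it, with no migration step and no C7=C8 isomer. In that respect it is better than steps 6 and 7 of the chosen route.
- Weak points: A2 has a plain methylene at C6. The equatorial C6 acetate would have to be introduced late on an unactivated position with no directing group, which is the decisive gap. The side chain of A2 stops at C12 and needs two more carbons before any lactonisation. Enantioselective proton-initiated bicyclisations are uneven in selectivity and usually need a stoichiometric chiral acid.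
- Comparison: the chosen route takes C5, C6 and C10 ready-made from 1 and spends its steps on the side chain. Alternative 1 is more general for analogues but longer and unsolved at C6.

**Alternative 2:** Ring A is cut at C1–C10 and C4–C5, back to the dimethylbenzoquinone A3 and the siloxy diene A4. A Diels–Alder reaction under a chiral Lewis acid gives the cis-fused adduct A5.
- Merits: it is convergent, it sets the quaternary C10, and it leaves carbonyl groups at C6 and C9. A C9 ketone invites direct addition of the whole side chain to make the tertiary alcohol, which is more convergent than anything in the chosen route.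
- Weak points: A4 carries a cis methyl on its reacting terminus, so the s-cis conformer is disfavoured, and the cycloaddition must join that fully substituted carbon to a methyl-bearing quinone alkene. A5 is cis-fused and needs epimerisation at C5. The C2 oxygen must be removed, and C6, C7=C8 and C8 all need separate redox adjustment. A nucleophile adding to the C9 ketone would come from the α face, anti to C20, and place the hydroxyl β, which is the wrong C9 configuration.
- Comparison: the chosen route sets C9 by oxygen delivery on the α face and needs no redox steps on the ring.

**Alternative 3:** The C6–O and C9–O bonds are cut together, back to the ring B diene A6. Sensitised photooxygenation adds oxygen [4+2] across C6 and C9 from the α face to give the endoperoxide A7.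
- Merits: two C–O bonds and both α configurations arise in one step under neutral conditions, with no carbocation and therefore no risk of methyl migration. On that count it is better than the key step.
- Weak points: A6 would have to be made from a larixol-type precursor by throwing away the C6 oxygen that is already there, or built from scratch. The tetrasubstituted C8=C9 alkene of A6 is a good ene partner, so allylic hydroperoxides at C17 or C11 would compete. After O–O cleavage the C7=C8 alkene must be reduced with hydrogen entering C8 from the β face, syn to C20. The open α face would give the axial C17 methyl, and nothing can correct C8 afterwards. The side chain again ends at C12.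
- Comparison: the chosen route sets C8 under equilibrium and keeps the C6 oxygen of 1.

Key step: step 8

Remark on the chemistry: C13 and C14 of compounds 16 to 19 form as a diastereomer mixture and are left undefined, because both become trigonal in step 11. Compounds 1 and 14 are taken as purchased. Short-lived species (carbocations, tetrahedral adducts, manganate esters) are not numbered.

## Route

Step 1
Reactants: 1 (+)-larixol
Product: 2 6α-hydroxy-14,15-dinorlabd-8(17)-en-13-one
Conditions: KMnO4, acetone/H2O, 0 °C to rt
Reagents that add atoms: none
Why: Permanganate degradation of a tertiary vinyl carbinol to a methyl ketone: the unhindered monosubstituted C14=C15 alkene is dihydroxylated much faster than the hindered exocyclic C8=C17 alkene, and glycol cleavage with oxidative loss of C14 and C15 leaves the C13 ketone, whose oxygen is the original C13 hydroxyl oxygen; no ring stereocentre is touched.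

Step 2
Reactants: 2 6α-hydroxy-14,15-dinorlabd-8(17)-en-13-one
Product: 4 6α-hydroxy-14,15,16-trinorlabd-8(17)-en-13-oic acid, via tribromomethyl ketone 3 (not isolated)
Conditions: Br2, NaOH, dioxane/H2O, 0 to 10 °C; then aq. HCl
Reagents that add atoms: sodium hydroxide, [Na+].[OH-] (carboxyl oxygen); bromine, BrBr (only in intermediate 3)
Why: Haloform reaction: the methyl group is brominated three times through the enolate and hydroxide then cleaves the C13–CBr3 bond; in cold alkaline hypobromite the positive-bromine species is too weak an electrophile to add to the hindered alkene or to oxidise the hindered C6 carbinol at a competitive rate.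

Step 3
Reactants: 4 6α-hydroxy-14,15,16-trinorlabd-8(17)-en-13-oic acid
Product: 6 6α-acetoxy-14,15,16-trinorlabd-8(17)-en-13-oic acid, via mixed acetic anhydride 5 (not isolated)
Conditions: Ac2O, pyridine, DMAP (cat.), rt; then H2O
Reagents that add atoms: acetic anhydride, CC(=O)OC(C)=O; water, O (hydrolysis of 5)
Why: DMAP-catalysed O-acetylation of the secondary 6α-alcohol; the carboxyl group is carried transiently as mixed anhydride 5, which water cleaves back during work-up.

Step 4
Reactants: 6 6α-acetoxy-14,15,16-trinorlabd-8(17)-en-13-oic acid
Product: 8 6α-acetoxy-16-diazo-14,15-dinorlabd-8(17)-en-13-one, via acid chloride 7 (not isolated)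
Conditions: (COCl)2, DMF (cat.), CH2Cl2, 0 °C to rt; then Me3SiCHN2, THF/MeCN, 0 °C
Reagents that add atoms: (trimethylsilyl)diazomethane, C[Si](C)(C)C=[N+]=[N-] (CHN2 unit); oxalyl chloride, O=C(Cl)C(=O)Cl (chlorine, only in intermediate 7)
Why: First half of the Arndt–Eistert homologation: the acid chloride acylates the diazo carbon and chloride removes the silyl group; any acid-induced movement of the exocyclic alkene is harmless because that alkene is equilibrated on purpose in step 6.

Step 5
Reactants: 8 6α-acetoxy-16-diazo-14,15-dinorlabd-8(17)-en-13-one
Product: 10 methyl 6α-acetoxy-14,15-dinorlabd-8(17)-en-16-oate, via ketene 9 (not isolated)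
Conditions: PhCO2Ag (cat.), Et3N, MeOH/THF, rt, dark
Reagents that add atoms: methanol, CO
Why: Silver-catalysed Wolff rearrangement: loss of N2 with 1,2-shift of the C12 methylene gives ketene 9, which methanol traps as the homologous ester; the migrating carbon is a CH2, so no stereocentre is involved.

Step 6
Reactants: 10 methyl 6α-acetoxy-14,15-dinorlabd-8(17)-en-16-oate
Product: 11 methyl 6α-acetoxy-14,15-dinorlabd-8-en-16-oate
Conditions: TsOH·H2O (cat.), benzene, 60 °C
Reagents that add atoms: none
Why: Acid-catalysed alkene isomerisation through the tertiary C8 cation: protonation at C17 and proton loss from C9 move the double bond into the tetrasubstituted, thermodynamically preferred C8=C9 position; any C7=C8 isomer carried along re-enters the same cation manifold in step 8, and the methyl ester cannot lactonise without first losing its alkyl group.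

Step 7
Reactants: 11 methyl 6α-acetoxy-14,15-dinorlabd-8-en-16-oate
Product: 12 6α-acetoxy-14,15-dinorlabd-8-en-16-oic acid
Conditions: LiI, pyridine, reflux; then aq. HCl
Reagents that add atoms: none
Why: SN2 dealkylation of a methyl ester by iodide: attack at the ester methyl carbon frees the carboxylate with no acyl-transfer chemistry, so the C6 acetate, which offers iodide only a hindered secondary carbon, should remain, and the non-acidic medium cannot start the lactonisation early.

Step 8
Reactants: 12 6α-acetoxy-14,15-dinorlabd-8-en-16-oic acid
Product: 13 6α-acetoxy-14,15-dinor-8βH-labdan-16,9α-olide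
Conditions: TfOH (0.2 equiv), CH2Cl2, 0 °C to rt
Reagents that add atoms: none
Why: TfOH protonates C8 of the tetrasubstituted alkene to give the tertiary C9 carbocation, the carboxyl oxygen four atoms away adds to it, and loss of the carboxyl proton returns the acid, so the catalyst turns over. The closest known reaction type is the Brønsted-acid-catalysed hydro-lactonisation of alkenoic acids through a tertiary carbocation. The one ring closed is the spiro δ-lactone O–C9–C11–C12–C13–C16, a six-membered exo capture of the cation by the tethered carboxyl; closure onto the alternative C8 cation would need a seven-membered ring and reverts. C9 is controlled by the axial C10 methyl, which screens the β face so that oxygen enters axially on the α face and C11 stays equatorial. C8 is controlled thermodynamically: protonation, proton loss and alkyl–oxygen ionisation of the lactone are all reversible, so the isomer with hydrogen axial (β) and the C17 methyl equatorial (α), free of a 1,3-diaxial methyl–methyl contact with C20, should accumulate. The step needs site selectivity between the C8 and C9 cations, trans-diaxial delivery of H and O, and capture faster than 1,2-shift of the C10 methyl; ring size, the reversibility just described and the proximity of the tether secure these in turn. The C6 acetate is a non-nucleophilic equatorial spectator whose inductive pull, felt more strongly at C8 than at C9, also disfavours the C8 cation and the C7=C8 isomer derived from it.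

Step 9
Reactants: 13 6α-acetoxy-14,15-dinor-8βH-labdan-16,9α-olide; 14 (tert-butyldimethylsilyloxy)acetaldehyde
Product: 16 6α-acetoxy-15-(tert-butyldimethylsilyloxy)-14-hydroxy-8βH-labdan-16,9α-olide, via lithium enolate 15 (not isolated)
Conditions: LiN(SiMe3)2 (1.05 equiv), THF, −78 °C; then 14, −78 °C; AcOH quench
Reagents that add atoms: lithium bis(trimethylsilyl)amide, [Li]N([Si](C)(C)C)[Si](C)(C)C (lithium, only in intermediate 15)
Why: Lactone enolate aldol addition: the α-methylene of a δ-lactone is several pKa units more acidic than the methyl of an acyclic acetate, so one equivalent of amide base at low temperature should enolise C13 selectively, and the enolate adds to the unhindered aldehyde; the new centres C13 and C14 form as a mixture that does not matter because both become sp2 in step 11.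

Step 10
Reactants: 16 6α-acetoxy-15-(tert-butyldimethylsilyloxy)-14-hydroxy-8βH-labdan-16,9α-olide
Product: 18 6α-acetoxy-9α,14-dihydroxy-8βH-labdan-16,15-olide, via desilylated diol 17 (not isolated)
Conditions: HF·pyridine, THF, 0 °C to rt
Reagents that add atoms: none
Why: Fluoride cleaves the primary silyl ether, and the freed C15 hydroxyl of 17 attacks the lactone carbonyl in a 5-exo-trig acyl transfer (translactonisation) under the mildly acidic conditions; the γ-lactone of a primary alcohol is favoured over the δ-lactone of the congested tertiary C9 alcohol, and C9 keeps its configuration because only the acyl–oxygen bond breaks.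

Step 11
Reactants: 18 6α-acetoxy-9α,14-dihydroxy-8βH-labdan-16,15-olide
Product: 20 6α-acetoxy-9α-hydroxy-8βH-labd-13-en-16,15-olide, via C14 mesylate 19 (not isolated)
Conditions: MsCl, Et3N, CH2Cl2, 0 °C; then DBU, rt
Reagents that add atoms: methanesulfonyl chloride, CS(=O)(=O)Cl (mesyl group, only in intermediate 19)
Why: Sulfonylation of the secondary C14 hydroxyl (the tertiary, neopentyl-like C9 hydroxyl should not react) followed by E1cB elimination through the lactone enolate gives the conjugated α-substituted butenolide; no ring stereocentre is touched.

## Compound list

1 | (+)-larixol, (13S)-labda-8(17),14-diene-6α,13-diol | O[C@H]1CC(=C)[C@H](CC[C@](C)(O)C=C)[C@@]2(C)CCCC(C)(C)[C@H]12 | starting material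
2 | 6α-hydroxy-14,15-dinorlabd-8(17)-en-13-one | O[C@H]1CC(=C)[C@H](CCC(C)=O)[C@@]2(C)CCCC(C)(C)[C@H]12 | intermediate
3 | 16,16,16-tribromo-6α-hydroxy-14,15-dinorlabd-8(17)-en-13-one | O[C@H]1CC(=C)[C@H](CCC(=O)C(Br)(Br)Br)[C@@]2(C)CCCC(C)(C)[C@H]12 | intermediate (not isolated)
4 | 6α-hydroxy-14,15,16-trinorlabd-8(17)-en-13-oic acid | O[C@H]1CC(=C)[C@H](CCC(=O)O)[C@@]2(C)CCCC(C)(C)[C@H]12 | intermediate
5 | acetic 6α-acetoxy-14,15,16-trinorlabd-8(17)-en-13-oic anhydride | CC(=O)O[C@H]1CC(=C)[C@H](CCC(=O)OC(C)=O)[C@@]2(C)CCCC(C)(C)[C@H]12 | intermediate (not isolated)
6 | 6α-acetoxy-14,15,16-trinorlabd-8(17)-en-13-oic acid | CC(=O)O[C@H]1CC(=C)[C@H](CCC(=O)O)[C@@]2(C)CCCC(C)(C)[C@H]12 | intermediate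
7 | 6α-acetoxy-14,15,16-trinorlabd-8(17)-en-13-oyl chloride | CC(=O)O[C@H]1CC(=C)[C@H](CCC(=O)Cl)[C@@]2(C)CCCC(C)(C)[C@H]12 | intermediate (not isolated)
8 | 6α-acetoxy-16-diazo-14,15-dinorlabd-8(17)-en-13-one (diazomethyl ketone of 6) | CC(=O)O[C@H]1CC(=C)[C@H](CCC(=O)C=[N+]=[N-])[C@@]2(C)CCCC(C)(C)[C@H]12 | intermediate
9 | ketene from 8, (decalinyl)CH2CH2CH=C=O | CC(=O)O[C@H]1CC(=C)[C@H](CCC=C=O)[C@@]2(C)CCCC(C)(C)[C@H]12 | intermediate (not isolated)
10 | methyl 6α-acetoxy-14,15-dinorlabd-8(17)-en-16-oate | CC(=O)O[C@H]1CC(=C)[C@H](CCCC(=O)OC)[C@@]2(C)CCCC(C)(C)[C@H]12 | intermediate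
11 | methyl 6α-acetoxy-14,15-dinorlabd-8-en-16-oate | CC(=O)O[C@H]1CC(C)=C(CCCC(=O)OC)[C@@]2(C)CCCC(C)(C)[C@H]12 | intermediate
12 | 6α-acetoxy-14,15-dinorlabd-8-en-16-oic acid | CC(=O)O[C@H]1CC(C)=C(CCCC(=O)O)[C@@]2(C)CCCC(C)(C)[C@H]12 | intermediate
13 | 6α-acetoxy-14,15-dinor-8βH-labdan-16,9α-olide (8α-methyl) | CC(=O)O[C@H]1C[C@@H](C)[C@](OC3=O)(CCC3)[C@@]2(C)CCCC(C)(C)[C@H]12 | intermediate
14 | (tert-butyldimethylsilyloxy)acetaldehyde | O=CCO[Si](C)(C)C(C)(C)C | starting material
15 | lithium enolate of 13 (C13=C16–OLi) | CC(=O)O[C@H]1C[C@@H](C)[C@@]3(OC(O[Li])=CCC3)[C@@]2(C)CCCC(C)(C)[C@H]12 | intermediate (not isolated)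
16 | 6α-acetoxy-15-(tert-butyldimethylsilyloxy)-14-hydroxy-8βH-labdan-16,9α-olide (C13, C14 mixture) | CC(=O)O[C@H]1C[C@@H](C)[C@](OC3=O)(CCC3C(O)CO[Si](C)(C)C(C)(C)C)[C@@]2(C)CCCC(C)(C)[C@H]12 | intermediate
17 | 6α-acetoxy-14,15-dihydroxy-8βH-labdan-16,9α-olide (C13, C14 mixture) | CC(=O)O[C@H]1C[C@@H](C)[C@](OC3=O)(CCC3C(O)CO)[C@@]2(C)CCCC(C)(C)[C@H]12 | intermediate (not isolated)
18 | 6α-acetoxy-9α,14-dihydroxy-8βH-labdan-16,15-olide (C13, C14 mixture) | CC(=O)O[C@H]1C[C@@H](C)[C@](O)(CCC3C(O)COC3=O)[C@@]2(C)CCCC(C)(C)[C@H]12 | intermediate
19 | 6α-acetoxy-9α-hydroxy-14-(methanesulfonyloxy)-8βH-labdan-16,15-olide (C13, C14 mixture) | CC(=O)O[C@H]1C[C@@H](C)[C@](O)(CCC3C(OS(C)(=O)=O)COC3=O)[C@@]2(C)CCCC(C)(C)[C@H]12 | intermediate (not isolated)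
20 | 6α-acetoxy-9α-hydroxy-8βH-labd-13-en-16,15-olide (8α-methyl) | CC(=O)O[C@H]1C[C@@H](C)[C@](O)(CCC2=CCOC2=O)[C@@]2(C)CCCC(C)(C)[C@H]12 | target

## Step count and least certain steps

Total: 11 steps. Longest linear sequence: 11 steps, from 1 (compound 14 is purchased).

**Step 8 (key step).** The C9 cation may be diverted before the carboxyl captures it. A 1,2-shift of the axial C10 methyl would start a backbone rearrangement. Drift through the C8 cation to the C7=C8 isomer would make the C6 acetate allylic, so that it ionises with loss of acetic acid. The addition may also stop short of completion because the spiro centre is congested. Fallback: from 12 directly to 13 by an organic photoredox hydro-lactonisation, using 9-mesityl-10-methylacridinium tetrafluoroborate and (PhS)2 (both catalytic) with 2,6-lutidine in 1,2-dichloroethane under 450 nm light. The excited acridinium oxidises the electron-rich tetrasubstituted alkene to its radical cation, the carboxyl adds at C9 in the six-membered mode from the α face, and thiophenol formed in the flask transfers a hydrogen atom to the C8 radical. No closed-shell carbocation is formed, so neither methyl shift nor acetate ionisation can begin. C8 is then set kinetically by hydrogen-atom transfer and not by equilibration, which is the weaker point of this variant. It makes no compound outside the list and returns at 13.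

**Step 9.** The deprotonation may lose site selectivity, with the C6 acetate enolised alongside the lactone and the aldehyde then adding at the acetyl group. Fallback, from 12 to 20 with the acetate placed last:
- Saponification of 12 (KOH, MeOH/H2O, reflux) gives 6α-hydroxy-14,15-dinorlabd-8-en-16-oic acid F1.
- The TfOH lactonisation of step 8 applied to F1 gives 6α-hydroxy-14,15-dinor-8βH-labdan-16,9α-olide F2.
- Two equivalents of LiN(iPr)2 convert F2 into the dilithium alkoxide–enolate F3, which has no competing ester and adds to 14 to give 15-(tert-butyldimethylsilyloxy)-6α,14-dihydroxy-8βH-labdan-16,9α-olide F4.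
- HF·pyridine gives the desilylated triol lactone 6α,14,15-trihydroxy-8βH-labdan-16,9α-olide F5 in the flask, which translactonises to 6α,9α,14-trihydroxy-8βH-labdan-16,15-olide F6.
- Ac2O, DMAP and pyridine acetylate the two secondary hydroxyls but not the tertiary one, giving 6α,14-diacetoxy-9α-hydroxy-8βH-labdan-16,15-olide F7.
- DBU eliminates acetic acid across C13–C14, and the sequence returns at 20.

**Step 6.** The double bond may migrate incompletely. The ester carbonyl may capture the C9 cation early with loss of the ester methyl. The minor C7=C8 isomer may lose acetic acid under acid. Fallback: from 8, Wolff rearrangement in aqueous THF (PhCO2Ag cat., Et3N) gives, through ketene 9, 6α-acetoxy-14,15-dinorlabd-8(17)-en-16-oic acid F8. Exposure of F8 to TfOH in CH2Cl2 moves the alkene and closes the lactone in one operation, with 12 only a flask intermediate. The sequence returns at 13 and saves two steps.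

**Step 2.** Positive bromine may attack the exocyclic alkene, or the C6 carbinol may be oxidised, during the degradation. Fallback: from 2, I2 in pyridine at 100 °C (Ortoleva–King reaction: reversible α-iodination, then irreversible SN2 capture of the primary iodide by pyridine) gives 1-[6α-hydroxy-13-oxo-14,15-dinorlabd-8(17)-en-16-yl]pyridinium iodide F9. Aqueous NaOH then cleaves the C13–C16 bond of F9, and acidification returns the sequence at 4 without any hypohalite.

## Further compounds

F0 | step 8 | none | none
F1 | step 9 | 6α-hydroxy-14,15-dinorlabd-8-en-16-oic acid | O[C@H]1CC(C)=C(CCCC(=O)O)[C@@]2(C)CCCC(C)(C)[C@H]12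
F2 | step 9 | 6α-hydroxy-14,15-dinor-8βH-labdan-16,9α-olide | O[C@H]1C[C@@H](C)[C@](OC3=O)(CCC3)[C@@]2(C)CCCC(C)(C)[C@H]12
F3 | step 9 | dilithium alkoxide–enolate of F2 | [Li]O[C@H]1C[C@@H](C)[C@@]3(OC(O[Li])=CCC3)[C@@]2(C)CCCC(C)(C)[C@H]12
F4 | step 9 | 15-(tert-butyldimethylsilyloxy)-6α,14-dihydroxy-8βH-labdan-16,9α-olide (C13, C14 mixture) | O[C@H]1C[C@@H](C)[C@](OC3=O)(CCC3C(O)CO[Si](C)(C)C(C)(C)C)[C@@]2(C)CCCC(C)(C)[C@H]12
F5 | step 9 | 6α,14,15-trihydroxy-8βH-labdan-16,9α-olide (C13, C14 mixture) | O[C@H]1C[C@@H](C)[C@](OC3=O)(CCC3C(O)CO)[C@@]2(C)CCCC(C)(C)[C@H]12
F6 | step 9 | 6α,9α,14-trihydroxy-8βH-labdan-16,15-olide (C13, C14 mixture) | O[C@H]1C[C@@H](C)[C@](O)(CCC3C(O)COC3=O)[C@@]2(C)CCCC(C)(C)[C@H]12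
F7 | step 9 | 6α,14-diacetoxy-9α-hydroxy-8βH-labdan-16,15-olide (C13, C14 mixture) | CC(=O)O[C@H]1C[C@@H](C)[C@](O)(CCC3C(OC(C)=O)COC3=O)[C@@]2(C)CCCC(C)(C)[C@H]12
F8 | step 6 | 6α-acetoxy-14,15-dinorlabd-8(17)-en-16-oic acid | CC(=O)O[C@H]1CC(=C)[C@H](CCCC(=O)O)[C@@]2(C)CCCC(C)(C)[C@H]12
F9 | step 2 | 1-[6α-hydroxy-13-oxo-14,15-dinorlabd-8(17)-en-16-yl]pyridinium iodide | O[C@H]1CC(=C)[C@H](CCC(=O)C[n+]3ccccc3)[C@@]2(C)CCCC(C)(C)[C@H]12.[I-]
A1 | alternative 1 | (7E)-4,8,12-trimethyl-3-(trimethylsilyl)trideca-3,7,11-trien-1-yl pivalate | CC(C)=CCC/C(C)=C/CCC(C)=C(CCOC(=O)C(C)(C)C)[Si](C)(C)C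
A2 | alternative 1 | 13,14,15,16-tetranorlabd-8-en-12-yl pivalate | C1CC(C)=C(CCOC(=O)C(C)(C)C)[C@@]2(C)CCCC(C)(C)[C@H]12
A3 | alternative 2 | 2,6-dimethyl-1,4-benzoquinone | CC1=CC(=O)C=C(C)C1=O
A4 | alternative 2 | 2-(tert-butyldimethylsilyloxy)-4-methylpenta-1,3-diene | C=C(O[Si](C)(C)C(C)(C)C)C=C(C)C
A5 | alternative 2 | cis-fused adduct, 2-(tert-butyldimethylsilyloxy)-4,4,8,10-tetramethyloctalin-2,7-diene-6,9-dione (labdane numbering) | O=C1C=C(C)C(=O)[C@@]2(C)CC(O[Si](C)(C)C(C)(C)C)=CC(C)(C)[C@@H]12
A6 | alternative 3 | 13,14,15,16-tetranorlabda-6,8-dien-12-yl tert-butyldimethylsilyl ether | C1=CC(C)=C(CCO[Si](C)(C)C(C)(C)C)[C@@]2(C)CCCC(C)(C)[C@H]12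
A7 | alternative 3 | 6α,9α-epidioxy-13,14,15,16-tetranorlabd-7-en-12-yl tert-butyldimethylsilyl ether | O3[C@H]1C=C(C)[C@](O3)(CCO[Si](C)(C)C(C)(C)C)[C@@]2(C)CCCC(C)(C)[C@H]12
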